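The target is achiral: an unbranched, heteroatom-free (CH2)12 chain ties C6 of ring A (the salicylic acid benzene ring) to ring B (the terminal phenyl). The key step exploits the fact that the C4'–C5' bond of this chain (counted from ring A) lies between plain methylenes, so each half can arrive as an unstabilised primary radical. A crossed Kolbe electrolysis forms that bond in one operation: two carboxylic acids, each one carbon longer than its half, lose CO2 at a platinum anode and the radicals combine. The precursors are 9-phenylnonanoic acid and a 5-arylpentanoic acid whose 1,3-benzodioxin-4-one ring masks phenol and aryl carboxyl together; one hydrolysis then releases the target.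

Key step: step 4

Remark: the target has no stereocentre or stereogenic double bond, so the required single stereoisomer is the compound itself. Compounds 1, 3 and 6 are taken as catalogue compounds.

Step 1
Reactants: 1 5-hydroxy-2,2-dimethyl-4H-1,3-benzodioxin-4-one
Product: 2 2,2-dimethyl-4-oxo-4H-1,3-benzodioxin-5-yl trifluoromethanesulfonate
Conditions: Tf2O, pyridine, CH2Cl2, 0 °C to rt
Reagents that add atoms: trifluoromethanesulfonic anhydride, O=S(=O)(OS(=O)(=O)C(F)(F)F)C(F)(F)F
Why: Aryl triflate formation should be clean because the phenolic oxygen is the only nucleophilic site and the acyl acetal is inert to these non-aqueous, weakly basic conditions.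

Step 2
Reactants: 2 2,2-dimethyl-4-oxo-4H-1,3-benzodioxin-5-yl trifluoromethanesulfonate; 3 benzyl pent-4-ynoate
Product: 4 benzyl 5-(2,2-dimethyl-4-oxo-4H-1,3-benzodioxin-5-yl)pent-4-ynoate
Conditions: Pd(PPh3)2Cl2 (5 mol%), CuI (10 mol%), Et3N, degassed DMF, 60 °C
Reagents that add atoms: none
Why: Sonogashira coupling: the triflate, activated for oxidative addition by the ortho carbonyl, should couple with the copper acetylide of 3 to form the C(sp2)–C(sp) bond, while the benzyl ester keeps the carboxyl from cyclising onto the alkyne and the dioxinone tolerates the amine base.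

Step 3
Reactants: 4 benzyl 5-(2,2-dimethyl-4-oxo-4H-1,3-benzodioxin-5-yl)pent-4-ynoate
Product: 5 5-(2,2-dimethyl-4-oxo-4H-1,3-benzodioxin-5-yl)pentanoic acid
Conditions: H2 (1 atm), 10% Pd/C, EtOAc, rt
Reagents that add atoms: none
Why: Heterogeneous catalytic hydrogenation should saturate the alkyne to the tetramethylene chain and cleave the benzyl ester by hydrogenolysis in the same operation, while the dioxinone (no benzylic C–O bond) and the arene stay untouched.

Step 4
Reactants: 5 5-(2,2-dimethyl-4-oxo-4H-1,3-benzodioxin-5-yl)pentanoic acid; 6 9-phenylnonanoic acid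
Product: 7 2,2-dimethyl-5-(12-phenyldodecyl)-4H-1,3-benzodioxin-4-one
Conditions: smooth Pt anode / Pt cathode, undivided cell, constant current (ca. 0.2 A cm-2), 5 (1 equiv), 6 (4 equiv), KOH (10 mol% of total acid), MeOH, 45 °C, stopped while still weakly acidic
Reagents that add atoms: none
Why: Crossed Kolbe electrolysis: at the platinum anode the carboxylates of 5 and 6 are each oxidised by one electron to acyloxy radicals, which lose CO2 to give the 4-arylbutyl and 8-phenyloctyl primary radicals; these combine in the dense radical layer at the electrode to form the CH2–CH2 bond, while protons are reduced to H2 at the cathode. The closest known reaction type is the mixed Kolbe coupling of two unbranched fatty acids used to build long-chain acids and hydrocarbons. No ring is closed and no stereocentre is formed. The step needs radical coupling to win over further oxidation to a carbocation (Hofer–Moest path) and over oxidation of the arenes: both radicals are unstabilised primary radicals with no α-substituent and at least three CH2 groups between the radical carbon and a ring, the dioxinone ring is deactivated by its acyl group, and high current density on smooth Pt in weakly acidic methanol favours the one-electron path. Cross-coupling over homo-coupling is secured only statistically, by the fourfold excess of the simpler acid 6, whose homodimer is a non-polar hydrocarbon that should separate easily from the polar cross-product on silica. Stopping the electrolysis while the medium is still acidic should keep methoxide from building up and opening the dioxinone.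

Step 5
Reactants: 7 2,2-dimethyl-5-(12-phenyldodecyl)-4H-1,3-benzodioxin-4-one
Product: 9 2-hydroxy-6-(12-phenyldodecyl)benzoic acid (target), via dipotassium 2-oxido-6-(12-phenyldodecyl)benzoate 8 (not isolated)
Conditions: aq. KOH (5 M), THF, 60 °C; then 1 M HCl, 0 °C, to pH 2
Reagents that add atoms: potassium hydroxide, [K+].[OH-]
Why: Saponification of the acyl acetal: hydroxide adds to the lactone carbonyl, the ring opens and the hemiketal loses acetone to give the dipotassium phenoxide–carboxylate 8, which cold acidification converts to the free salicylic acid without heating that could cause decarboxylation.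

Compound list
1 | 5-hydroxy-2,2-dimethyl-4H-1,3-benzodioxin-4-one | CC1(C)OC(=O)c2c(O)cccc2O1 | starting material
2 | 2,2-dimethyl-4-oxo-4H-1,3-benzodioxin-5-yl trifluoromethanesulfonate | CC1(C)OC(=O)c2c(OS(=O)(=O)C(F)(F)F)cccc2O1 | intermediate
3 | benzyl pent-4-ynoate | C#CCCC(=O)OCc1ccccc1 | starting material
4 | benzyl 5-(2,2-dimethyl-4-oxo-4H-1,3-benzodioxin-5-yl)pent-4-ynoate | CC1(C)OC(=O)c2c(C#CCCC(=O)OCc3ccccc3)cccc2O1 | intermediate
5 | 5-(2,2-dimethyl-4-oxo-4H-1,3-benzodioxin-5-yl)pentanoic acid | CC1(C)OC(=O)c2c(CCCCC(=O)O)cccc2O1 | intermediate
6 | 9-phenylnonanoic acid | OC(=O)CCCCCCCCc1ccccc1 | starting material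
7 | 2,2-dimethyl-5-(12-phenyldodecyl)-4H-1,3-benzodioxin-4-one | CC1(C)OC(=O)c2c(CCCCCCCCCCCCc3ccccc3)cccc2O1 | intermediate
8 | dipotassium 2-oxido-6-(12-phenyldodecyl)benzoate | [K+].[K+].[O-]C(=O)c1c([O-])cccc1CCCCCCCCCCCCc1ccccc1 | intermediate
9 | 2-hydroxy-6-(12-phenyldodecyl)benzoic acid | O=C(O)c1c(O)cccc1CCCCCCCCCCCCc1ccccc1 | target

Total step count: 5. Longest linear sequence: 5 steps (1 → 2 → 4 → 5 → 7 → 9).

Steps most likely to fail

Step 4. The coupling is statistical, so homo-coupling may consume 5. The primary radicals may be over-oxidised to cations and trapped by methanol, the rings may be oxidised at the anode, or the dioxinone may undergo methanolysis as the medium loses acid. The fallback sets out from 5 and replaces the radical–radical union by a cross-selective nickel-catalysed decarboxylative alkyl–alkyl coupling. Acid 5 is condensed with N-hydroxyphthalimide (N,N'-diisopropylcarbodiimide, cat. DMAP, CH2Cl2, rt) to give the redox-active ester 1,3-dioxoisoindolin-2-yl 5-(2,2-dimethyl-4-oxo-4H-1,3-benzodioxin-5-yl)pentanoate F1. In parallel, catalogue (8-bromooctyl)benzene (BrCCCCCCCCc1ccccc1) is treated with activated zinc dust and LiCl in THF to give (8-phenyloctyl)zinc bromide F2. F1 and F2 are joined with NiCl2·glyme and 4,4'-di-tert-butyl-2,2'-bipyridine in THF/DMF at rt, with loss of CO2 and phthalimide, and the sequence comes back to the route at 7.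

Step 2. Oxidative homo-coupling of the alkyne under Pd/Cu and sluggish oxidative addition or hydrolysis of the triflate may outrun the cross-coupling. The fallback sets out from 2 and builds the same chain by a B-alkyl Suzuki–Miyaura coupling. Benzyl pent-4-enoate (C=CCCC(=O)OCc1ccccc1) is hydroborated with 9-BBN-H in THF to give benzyl 5-(9-borabicyclo[3.3.1]nonan-9-yl)pentanoate F3. F3 is coupled with 2 (Pd(dppf)Cl2, K3PO4, THF/DMF, 60 °C) to give benzyl 5-(2,2-dimethyl-4-oxo-4H-1,3-benzodioxin-5-yl)pentanoate F4. Hydrogenolysis of F4 (H2, Pd/C, EtOAc) comes back to the route at 5.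

Step 5. Opening of the hindered acyl acetal may stall, and forcing conditions may cause loss of CO2 from the 2,6-disubstituted salicylic acid. The fallback sets out from 7 and avoids aqueous base and acid. Sodium benzyloxide (BnOH, NaH, THF, 0 °C to rt) opens the dioxinone with loss of acetone to give benzyl 2-hydroxy-6-(12-phenyldodecyl)benzoate F5. Neutral hydrogenolysis of F5 (H2, Pd/C, EtOAc, rt) comes back to the route at 9.

Further compounds
F1 | step 4 | 1,3-dioxoisoindolin-2-yl 5-(2,2-dimethyl-4-oxo-4H-1,3-benzodioxin-5-yl)pentanoate | CC1(C)OC(=O)c2c(CCCCC(=O)ON3C(=O)c4ccccc4C3=O)cccc2O1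
F2 | step 4 | (8-phenyloctyl)zinc bromide | Br[Zn]CCCCCCCCc1ccccc1
F3 | step 2 | benzyl 5-(9-borabicyclo[3.3.1]nonan-9-yl)pentanoate | O=C(CCCCB1C2CCCC1CCC2)OCc1ccccc1
F4 | step 2 | benzyl 5-(2,2-dimethyl-4-oxo-4H-1,3-benzodioxin-5-yl)pentanoate | CC1(C)OC(=O)c2c(CCCCC(=O)OCc3ccccc3)cccc2O1
F5 | step 5 | benzyl 2-hydroxy-6-(12-phenyldodecyl)benzoate | O=C(OCc1ccccc1)c1c(O)cccc1CCCCCCCCCCCCc1ccccc1
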